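**Retrosynthetic overview**
1. 19 <= 18. The methyl ester and 7-OH come from methanolysis of a temporary lactone, ring C (O7, C7, C8, benzylic CH, CH2, C=O). Chromanone numbering of 19 is used throughout; ring A is the benzene ring and ring B the dihydropyranone.
2. 18 <= 14 (key step). Electrophilic activation of a tertiary amide closes ring B at C4-C4a, and the C4 iminium so formed triggers a [3,3] shift of a 1,1-dimethylallyl group from O5 to C6. One flask makes two C-C bonds, fills ring A completely, fixes the cis C2/C3 pair and frees 5-OH.
3. Enabling feature: C4a is the only H-bearing carbon ortho to O1. It lies between C8a-O1 and C5-O5 and para to C7-O7, which makes it the most nucleophilic site of phloroglucinol ring A. O5 is peri to C4 and so is conjugated through C5=C4a with any pi-acceptor built at C4.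
4. 14 <= 9 + 13 by Mitsunobu inversion (O1-C2). 13 comes from methyl (S)-3-hydroxybutanoate. 9 comes from asymmetric CuH reduction of the flat coumarin 7, which is made from phloroglucinol by Pechmann condensation and 7-O-allylation.
5. Ring order: A (bought), C (step 1, made stereogenic in step 4), B (step 8), C opened (step 9).

Key step: step 8

Assumption: the (S) antipode of DTBM-SEGPHOS is taken to deliver hydride to the Si face of C4 of coumarin 7. If the sense of induction is the opposite, the (R) ligand is used and nothing else changes.

**Step 1**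
Reactants: 1 phloroglucinol; 2 ethyl 3-oxohexanoate
Product: 3 5,7-dihydroxy-4-propylcoumarin
Conditions: CF3SO3H, neat, 0 °C to rt
Reagents that add atoms: none
Why: Pechmann condensation (transesterification, attack of ring A on the activated ketone, dehydration) should give a single coumarin because all three ring positions of 1 are equivalent.

**Step 2**
Reactants: 4 2-methylbut-3-en-2-ol
Product: 6 tert-butyl (2-methylbut-3-en-2-yl) carbonate, via lithium alkoxide 5 (not isolated)
Conditions: n-BuLi, THF, -78 °C; Boc2O, -78 °C to rt; aq work-up
Reagents that add atoms: di-tert-butyl dicarbonate, CC(C)(C)OC(=O)OC(=O)OC(C)(C)C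
Why: O-acylation of the tertiary lithium alkoxide by the dicarbonate is a standard mixed-carbonate synthesis and avoids acid, which would ionise the tertiary allylic alcohol.

**Step 3**
Reactants: 3 5,7-dihydroxy-4-propylcoumarin; 6 tert-butyl (2-methylbut-3-en-2-yl) carbonate
Product: 7 5-hydroxy-7-[(2-methylbut-3-en-2-yl)oxy]-4-propylcoumarin
Conditions: Pd(PPh3)4 (5 mol %), 6 (1.05 equiv), THF, 0 °C
Reagents that add atoms: none
Why: Tsuji-Trost O-allylation: zerovalent palladium ionises 6 with loss of CO2 and tert-butoxide, the latter deprotonates the more acidic 7-OH (vinylogous to the lactone carbonyl), and this unhindered phenoxide should attack the tertiary end of the dimethylallyl complex under kinetic control while 5-OH is shielded by the peri propyl group.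

**Step 4**
Reactants: 7 5-hydroxy-7-[(2-methylbut-3-en-2-yl)oxy]-4-propylcoumarin
Product: 9 (4R)-5-hydroxy-7-[(2-methylbut-3-en-2-yl)oxy]-4-propyl-3,4-dihydrochromen-2-one, via silyl ketene acetal 8 (not isolated)
Conditions: Cu(OAc)2·H2O (3 mol %), (S)-DTBM-SEGPHOS (3 mol %), (EtO)2MeSiH (2.5 equiv), toluene, 0 °C, no added alcohol; then aq citric acid-THF
Reagents that add atoms: none
Why: Ligand-controlled asymmetric conjugate reduction by ligated CuH, close to known reductions of 4-substituted coumarins: 5-OH is first capped by dehydrogenative silylation, hydride goes to the Si face of C4 to set the (R) benzylic centre, and without added alcohol the enolate is held as silyl ketene acetal 8, which guards the lactone against 1,2-reduction until the mild acidic work-up.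

**Step 5**
Reactants: 10 methyl (S)-3-hydroxybutanoate
Product: 12 methyl (2S,3S)-3-hydroxy-2-methylbutanoate, via dilithio dianion 11 (not isolated)
Conditions: LiN(iPr)2 (LDA, 2.2 equiv), THF, -78 to -20 °C; MeI, DMPU, -78 to 0 °C; then AcOH
Reagents that add atoms: iodomethane, CI
Why: Fráter-Seebach alkylation: the lithium-chelated dianion 11 is methylated on the face opposite the carbinol methyl group, which should set C2 as (S) and give the anti (2S,3S) ester.

**Step 6**
Reactants: 12 methyl (2S,3S)-3-hydroxy-2-methylbutanoate
Product: 13 (2S,3S)-3-hydroxy-2-methyl-1-(pyrrolidin-1-yl)butan-1-one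
Conditions: pyrrolidine (neat, 5 equiv), 50 °C
Reagents that add atoms: pyrrolidine, C1CCNC1
Why: Direct aminolysis of the methyl ester by the strongly nucleophilic cyclic amine, assisted by the neighbouring hydroxyl group, touches no stereocentre and installs the tertiary amide needed for electrophilic activation.

**Step 7**
Reactants: 9 (4R)-5-hydroxy-7-[(2-methylbut-3-en-2-yl)oxy]-4-propyl-3,4-dihydrochromen-2-one; 13 (2S,3S)-3-hydroxy-2-methyl-1-(pyrrolidin-1-yl)butan-1-one
Product: 14 (2S,3R)-2-methyl-3-{[(4R)-7-[(2-methylbut-3-en-2-yl)oxy]-2-oxo-4-propyl-3,4-dihydrochromen-5-yl]oxy}-1-(pyrrolidin-1-yl)butan-1-one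
Conditions: PPh3, DIAD, toluene (1 M), 0 °C to rt, sonication
Reagents that add atoms: none
Why: Mitsunobu etherification: the phenoxide of 9 displaces the oxyphosphonium group of 13 in an SN2 step with inversion (carbinol S to ether R, the future C2), and the amide, being less acidic at its alpha carbon than an ester, should curb the competing elimination.

**Step 8**
Reactants: 14 (2S,3R)-2-methyl-3-{[(4R)-7-[(2-methylbut-3-en-2-yl)oxy]-2-oxo-4-propyl-3,4-dihydrochromen-5-yl]oxy}-1-(pyrrolidin-1-yl)butan-1-one
Product: 18 tricyclic keto lactone (cis-(2R,3S)-5-hydroxy-2,3-dimethyl-6-prenylchroman-4-one whose O7 and C8 carry the (R)-4-propyl-dihydropyranone ring C), via keteniminium triflate 15 (not isolated), via allyloxy iminium triflate 16 (not isolated), via prenyl iminium triflate 17 (not isolated)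
Conditions: Tf2O (1.1 equiv), 2,6-di-tert-butyl-4-methylpyridine (2.5 equiv), CH2Cl2, -78 °C to rt; then 35 °C; then H2O-THF, rt; citric acid wash
Reagents that add atoms: water, O
Why: Proposed new method: Tf2O O-triflates the pyrrolidide and the hindered pyridine removes the C3 proton to give keteniminium 15, whose slim sp carbon C4 is attacked by C4a of ring A (6-exo-dig, the C4=N bond that takes up the electrons lying outside new ring B while C3=C4 stays inside); loss of the C4a proton gives the 4-amino-2H-chromene, which the pyridinium triflate protonates at C3 to iminium 16. The closest known reaction types are the Vilsmeier-Haack-type cyclisation of triflic-anhydride-activated tertiary amides onto electron-rich arenes and the arene-keteniminium cyclisation, and the part without precedent is the second event, a charge-accelerated aromatic Claisen rearrangement related to the Lewis-acid-accelerated variants. In 16 the O5 lone pair is conjugated through C5=C4a with the C4 iminium and the tertiary allyl group is pressed against the pyrrolidinium ring, so the O5-C bond is weakened and the [3,3] shift to C6 should run near room temperature, after which tautomerisation gives 17 and water hydrolyses the iminium to ketone 18. C2 is untouched, whereas C3 is re-set: in the enamine the C2 methyl lies pseudoaxial to avoid the C3 methyl, so the bulky proton donor comes from the opposite face and gives the cis pair, direct closure without keteniminium formation would keep the same (3S) centre, and allylic 1,3-strain with the N-methylene denies the iminium the diequatorial trans form that drives epimerisation of the ketone. Site selectivity of the acylation is fixed by the O1 tether (C8, the other ortho carbon, carries ring C), the order of events by the fact that the Claisen trigger exists only once C4 is bonded to C4a, and its direction by C4a then being blocked so that only C6 is open. The benzylic centre, the lactone and the alkene should be inert to the buffered, non-nucleophilic medium.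

**Step 9**
Reactants: 18 tricyclic keto lactone
Product: 19 methyl (3R)-3-[(2R,3S)-5,7-dihydroxy-2,3-dimethyl-6-(3-methylbut-2-en-1-yl)-4-oxo-3,4-dihydro-2H-chromen-8-yl]hexanoate
Conditions: camphorsulfonic acid (10 mol %), MeOH, rt; NaHCO3 before concentration
Reagents that add atoms: methanol, CO
Why: Acid-catalysed transesterification of the aryl lactone by the solvent, driven by the excess of methanol and by relief of crowding between O7 and the prenyl group, frees 7-OH and forms the methyl ester under conditions too mild for enolisation at C3 or for cyclisation of the prenyl group onto a phenol.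

**Compound list**
1 | phloroglucinol | Oc1cc(O)cc(O)c1 | starting material
2 | ethyl 3-oxohexanoate | CCCC(=O)CC(=O)OCC | starting material
3 | 5,7-dihydroxy-4-propylcoumarin | CCCC1=CC(=O)Oc2cc(O)cc(O)c12 | intermediate
4 | 2-methylbut-3-en-2-ol | CC(C)(O)C=C | starting material
5 | lithium 2-methylbut-3-en-2-olate (not isolated) | CC(C)([O-])C=C.[Li+] | intermediate
6 | tert-butyl (2-methylbut-3-en-2-yl) carbonate | CC(C)(C)OC(=O)OC(C)(C)C=C | intermediate
7 | 5-hydroxy-7-[(2-methylbut-3-en-2-yl)oxy]-4-propylcoumarin | CCCC1=CC(=O)Oc2cc(OC(C)(C)C=C)cc(O)c12 | intermediate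
8 | (4R)-2,5-bis[diethoxy(methyl)silyloxy]-7-[(2-methylbut-3-en-2-yl)oxy]-4-propyl-4H-chromene, silyl ketene acetal (not isolated) | CCC[C@@H]1C=C(O[Si](C)(OCC)OCC)Oc2cc(OC(C)(C)C=C)cc(O[Si](C)(OCC)OCC)c12 | intermediate
9 | (4R)-5-hydroxy-7-[(2-methylbut-3-en-2-yl)oxy]-4-propyl-3,4-dihydrochromen-2-one | CCC[C@@H]1CC(=O)Oc2cc(OC(C)(C)C=C)cc(O)c12 | intermediate
10 | methyl (S)-3-hydroxybutanoate | C[C@H](O)CC(=O)OC | starting material
11 | dilithio alkoxide-enolate of 10 (not isolated) | C[C@H]([O-])C=C([O-])OC.[Li+].[Li+] | intermediate
12 | methyl (2S,3S)-3-hydroxy-2-methylbutanoate (anti) | C[C@H](O)[C@H](C)C(=O)OC | intermediate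
13 | (2S,3S)-3-hydroxy-2-methyl-1-(pyrrolidin-1-yl)butan-1-one | C[C@H](O)[C@H](C)C(=O)N1CCCC1 | intermediate
14 | (2S,3R)-2-methyl-3-{[(4R)-7-[(2-methylbut-3-en-2-yl)oxy]-2-oxo-4-propyl-3,4-dihydrochromen-5-yl]oxy}-1-(pyrrolidin-1-yl)butan-1-one | CCC[C@@H]1CC(=O)Oc2cc(OC(C)(C)C=C)cc(O[C@H](C)[C@H](C)C(=O)N3CCCC3)c12 | intermediate
15 | keteniminium triflate of 14 (C3=C4=N cumulene, C2 R, benzylic R; not isolated) | CCC[C@@H]1CC(=O)Oc2cc(OC(C)(C)C=C)cc(O[C@H](C)C(C)=C=[N+]3CCCC3)c12.[O-]S(=O)(=O)C(F)(F)F | intermediate
16 | ring-closed cis-2,3-dimethyl C4 pyrrolidinium-ylidene triflate, 5-O-(1,1-dimethylallyl), ring C intact (not isolated) | CCC[C@@H]1CC(=O)Oc2cc(OC(C)(C)C=C)c3c(O[C@H](C)[C@H](C)C3=[N+]4CCCC4)c12.[O-]S(=O)(=O)C(F)(F)F | intermediate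
17 | the same iminium triflate after the [3,3] shift: 5-OH, 6-prenyl (not isolated) | CCC[C@@H]1CC(=O)Oc2c(CC=C(C)C)c(O)c3c(O[C@H](C)[C@H](C)C3=[N+]4CCCC4)c12.[O-]S(=O)(=O)C(F)(F)F | intermediate
18 | tricyclic keto lactone: cis-(2R,3S)-5-hydroxy-2,3-dimethyl-6-prenylchroman-4-one with O7 and C8 joined through the (R)-CH(propyl)CH2C(=O) bridge | CCC[C@@H]1CC(=O)Oc2c(CC=C(C)C)c(O)c3c(O[C@H](C)[C@H](C)C3=O)c12 | intermediate
19 | methyl (3R)-3-[(2R,3S)-5,7-dihydroxy-2,3-dimethyl-6-(3-methylbut-2-en-1-yl)-4-oxo-3,4-dihydro-2H-chromen-8-yl]hexanoate | CCC[C@H](CC(=O)OC)c1c(O)c(CC=C(C)C)c(O)c2c1O[C@H](C)[C@H](C)C2=O | target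

**Total step count:** 9
**Longest linear sequence:** 6 steps (1, 3, 4, 7, 8, 9)

**Steps most likely to fail**

1. Step 8 (bears the label "Proposed new method:").
   - What may go wrong: the activated O5-C bond may break heterolytically, so that the allyl unit is lost instead of being transferred to C6. The crowded ortho-hydroxyaryl iminium may also hydrolyse slowly, with erosion at C3 or retro-oxa-Michael opening at C2.
   - Fallback (known chemistry only): it sets out from 14. The triflic anhydride activation is used for the Vilsmeier-Haack-type ring closure alone, and CF3CO2H is added before the water so that the tertiary allyl ether is cleaved on purpose. This should give the 5-hydroxy keto lactone without a C6 substituent F1.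
   - Camphorsulfonic acid in MeOH then opens ring C to the 6-unsubstituted dihydroxy methyl ester F2.
   - Tsuji-Trost O-allylation with 6 and Pd(PPh3)4 takes the free 7-OH, since 5-OH is tied up by chelation to C4=O, and gives the 7-O-(1,1-dimethylallyl) ether F3.
   - Heating in toluene at 110 °C brings about a thermal aromatic Claisen rearrangement to C6, the only open ortho carbon. The fallback comes back to the route at 19.

2. Step 7.
   - What may go wrong: the oxyphosphonium salt may eliminate to the unsaturated amide, and the ortho-substituted phenoxide may attack a branched secondary carbon only sluggishly.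
   - Fallback: it sets out from 12 and 9 and replaces hydroxyl activation by strain release.
   - LiOH in aqueous THF gives (2S,3S)-3-hydroxy-2-methylbutanoic acid F4.
   - Carboxyl activation with PhSO2Cl in pyridine closes it, with retention at both centres, to the trans beta-lactone (3S,4S)-3,4-dimethyloxetan-2-one F5.
   - The sodium phenoxide of 9 (NaH, DMF) opens F5 at C4 by alkyl-oxygen cleavage with SN2 inversion and gives the aryloxy acid F6.
   - Carbodiimide coupling (EDC, HOBt) with one equivalent of pyrrolidine comes back to the route at 14.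

3. Step 4.
   - What may go wrong: facial selectivity may be poor at the crowded, electron-rich C4. The lactone may undergo 1,2-reduction once it is protonated, or hydride may attack the allyl ether.
   - Fallback: it sets out from 1 and builds the stereocentre by C-C bond formation instead of reduction.
   - An oxidative carbene-catalysed annulation is run with (E)-hex-2-enal, a chiral aminoindanol-derived triazolium salt, iPr2NEt and 3,3',5,5'-tetra-tert-butyldiphenoquinone in THF. It passes through the unsaturated acyl azolium, joins its beta carbon to ring A and lactonises, giving (4R)-5,7-dihydroxy-4-propyl-3,4-dihydrochromen-2-one F7.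
   - Tsuji-Trost O-allylation with 6 and Pd(PPh3)4 at the less hindered 7-OH comes back to the route at 9.

**Further compounds**
F1 | step 8 | 5-hydroxy keto lactone without C6 substituent (18 lacking the prenyl group) | CCC[C@@H]1CC(=O)Oc2cc(O)c3c(O[C@H](C)[C@H](C)C3=O)c12
F2 | step 8 | methyl (3R)-3-[(2R,3S)-5,7-dihydroxy-2,3-dimethyl-4-oxo-3,4-dihydro-2H-chromen-8-yl]hexanoate | CCC[C@H](CC(=O)OC)c1c(O)cc(O)c2c1O[C@H](C)[C@H](C)C2=O
F3 | step 8 | methyl (3R)-3-{(2R,3S)-5-hydroxy-2,3-dimethyl-7-[(2-methylbut-3-en-2-yl)oxy]-4-oxo-3,4-dihydro-2H-chromen-8-yl}hexanoate | CCC[C@H](CC(=O)OC)c1c(OC(C)(C)C=C)cc(O)c2c1O[C@H](C)[C@H](C)C2=O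
F4 | step 7 | (2S,3S)-3-hydroxy-2-methylbutanoic acid | C[C@H](O)[C@H](C)C(=O)O
F5 | step 7 | (3S,4S)-3,4-dimethyloxetan-2-one (trans) | C[C@@H]1OC(=O)[C@H]1C
F6 | step 7 | (2S,3R)-2-methyl-3-{[(4R)-7-[(2-methylbut-3-en-2-yl)oxy]-2-oxo-4-propyl-3,4-dihydrochromen-5-yl]oxy}butanoic acid | CCC[C@@H]1CC(=O)Oc2cc(OC(C)(C)C=C)cc(O[C@H](C)[C@H](C)C(=O)O)c12
F7 | step 4 | (4R)-5,7-dihydroxy-4-propyl-3,4-dihydrochromen-2-one | CCC[C@@H]1CC(=O)Oc2cc(O)cc(O)c12
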